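**Retrosynthetic overview** (furanone locants: O1, C2 = carbonyl C, C3 = ring CH, C4 = ring C bearing CH2OH, C5 = stereocentre)
1. Hippolide E ⇐ spiro ortho ester 21 (aqueous acid unmasks the lactone carbonyl C2 and removes the silyl ether) ⇐ ester 20 (hydride reduction of the chain ester to CH2OH).
2. Key disconnection C2–C3: 20 ⇐ α-oxy ketone 16. C3 is introduced as a one-carbon alkylidene carbene on the C4 ketone and inserts into the C–H bond of an orthoformate carbon (the future C2) that already sits on O1.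
3. Enabling feature: in the ring O1–C2–C3=C4–C5, C2 lies 1,5 to C3 across C4–C5–O1, and C3 is an unsubstituted ring CH. A carbene at C3 therefore reaches a C2–H bond through a five-membered array, and because C3=C4 is endocyclic no alkene geometry has to be set.
4. 16 ⇐ Wittig reaction (E alkene of the chain) of keto-aldehyde 15 with homofarnesyl ylide 7 (from farnesol). 15 ⇐ double ozonolysis of diene 13 ⇐ (R)-dienol 12 by asymmetric allylboration of an α-substituted acrolein (sets C5).
5. Ring order: the temporary 1,3-dioxolane is attached in step 8; the only ring of the target, the furanone, is closed in step 11; the dioxolane is removed in step 13.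

Key step: step 11

Assumption: (2E,6E)-farnesol, 2-methylidenepropane-1,3-diol, (+)-B-methoxydiisopinocampheylborane, 2-methoxy-1,3-dioxolane and trimethylsilyldiazomethane are taken as commercial, and a mixed orthoformate is assumed to tolerate base, hydride and neutral ozonolysis but not acid.

**Route**

Step 1
Reactants: 1 (2E,6E)-farnesol
Product: 2 (2E,6E)-farnesal
Conditions: activated MnO2, CH2Cl2, rt
Reagents that add atoms: none
Why: Heterogeneous MnO2 oxidation is selective for the primary allylic alcohol and should leave the 2E geometry intact.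

Step 2
Reactants: 2 (2E,6E)-farnesal
Product: 3 (3E,7E)-4,8,12-trimethyltrideca-1,3,7,11-tetraene
Conditions: Ph3PCH3Br, KOtBu, THF, 0 °C → rt
Reagents that add atoms: methyltriphenylphosphonium bromide, C[P+](c1ccccc1)(c1ccccc1)c1ccccc1.[Br-]
Why: Wittig methylenation of the enal should give the terminal diene without touching the trisubstituted alkenes.

Step 3
Reactants: 3 (3E,7E)-4,8,12-trimethyltrideca-1,3,7,11-tetraene
Product: 5 ethyl (5E,9E)-2-bromo-6,10,14-trimethylpentadeca-5,9,13-trienoate (racemic), via B-alkyl-9-BBN 4 (not isolated)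
Conditions: 9-BBN, THF, 0 °C → rt; then Br2CHCO2Et, KOtBu, t-BuOH/THF, 0 °C
Reagents that add atoms: ethyl dibromoacetate, CCOC(=O)C(Br)Br
Why: 9-BBN hydroborates only the monosubstituted terminal alkene (boron at C1), and the primary B-alkyl group then migrates to the carbon of the dibromoacetate enolate with loss of bromide (organoborane α-alkylation of an α-halo ester) to give the α-bromo ester after protonolysis.

Step 4
Reactants: 5 ethyl (5E,9E)-2-bromo-6,10,14-trimethylpentadeca-5,9,13-trienoate
Product: 7 ethyl (5E,9E)-6,10,14-trimethyl-2-(triphenyl-λ5-phosphanylidene)pentadeca-5,9,13-trienoate, via phosphonium bromide 6 (not isolated)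
Conditions: PPh3, toluene, 90 °C; then 1 M aq NaOH, CH2Cl2, rt
Reagents that add atoms: triphenylphosphine, c1ccc(cc1)P(c1ccccc1)c1ccccc1
Why: SN2 displacement of the activated α-bromide by PPh3 and deprotonation of the acidic α-CH should give the isolable ester-stabilised ylide.

Step 5
Reactants: 8 2-methylidenepropane-1,3-diol
Product: 9 2-{[(tert-butyldimethylsilyl)oxy]methyl}prop-2-en-1-ol
Conditions: TBSCl (1 equiv), 8 (3 equiv), Et3N, DMAP (cat.), CH2Cl2, 0 °C
Reagents that add atoms: tert-butyldimethylsilyl chloride, CC(C)(C)[Si](C)(C)Cl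
Why: Monosilylation of the symmetric diol used in excess should give the mono-ether, and unreacted diol is removed with water.

Step 6
Reactants: 9 2-{[(tert-butyldimethylsilyl)oxy]methyl}prop-2-en-1-ol
Product: 10 2-{[(tert-butyldimethylsilyl)oxy]methyl}prop-2-enal
Conditions: activated MnO2, CH2Cl2, rt
Reagents that add atoms: none
Why: Allylic oxidation with MnO2 should give the α-substituted acrolein under neutral conditions, and it is used at once.

Step 7
Reactants: 10 2-{[(tert-butyldimethylsilyl)oxy]methyl}prop-2-enal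
Product: 12 (3R)-2-{[(tert-butyldimethylsilyl)oxy]methyl}hexa-1,5-dien-3-ol, via diisopinocampheylborinate 11 (not isolated)
Conditions: (+)-Ipc2BOMe, allylMgBr, Et2O, 0 °C → rt; then 10, −78 °C; then 3 M NaOH, 30% H2O2, 0 °C → rt
Reagents that add atoms: allylmagnesium bromide, C=CC[Mg]Br
Why: Brown allylboration through a closed chair transition state; the (+)-Ipc2B reagent (from (−)-α-pinene) should deliver allyl to the Re face of the enal carbonyl, which sets the carbinol that becomes C5 as (R).

Step 8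
Reactants: 12 (3R)-2-{[(tert-butyldimethylsilyl)oxy]methyl}hexa-1,5-dien-3-ol
Product: 13 2-{[(3R)-2-{[(tert-butyldimethylsilyl)oxy]methyl}hexa-1,5-dien-3-yl]oxy}-1,3-dioxolane
Conditions: 2-methoxy-1,3-dioxolane (excess), PPTS (cat.), benzene, 4 Å MS, rt; Et3N quench
Reagents that add atoms: 2-methoxy-1,3-dioxolane, COC1OCCO1
Why: Acid-catalysed ortho ester exchange of the exocyclic methoxy group, driven by removal of methanol, should put the future C2 on O1 as a base-stable orthoformate (a masked formate) without touching C5.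

Step 9
Reactants: 13 2-{[(3R)-2-{[(tert-butyldimethylsilyl)oxy]methyl}hexa-1,5-dien-3-yl]oxy}-1,3-dioxolane
Product: 15 (3R)-5-[(tert-butyldimethylsilyl)oxy]-3-(1,3-dioxolan-2-yloxy)-4-oxopentanal, via bis-ozonide 14 (not isolated)
Conditions: O3, CH2Cl2, NaHCO3, −78 °C (indicator end point); then PPh3, −78 °C → rt; used crude
Reagents that add atoms: ozone, [O-][O+]=O
Why: Ozonolysis should cleave the vinyl group to the aldehyde and the 1,1-disubstituted alkene to the C4 ketone at −78 °C far faster than ozone attacks the orthoformate C–H, and the neutral PPh3 reduction leaves C5 untouched.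

Step 10
Reactants: 15 (3R)-5-[(tert-butyldimethylsilyl)oxy]-3-(1,3-dioxolan-2-yloxy)-4-oxopentanal; 7 ethyl (5E,9E)-6,10,14-trimethyl-2-(triphenyl-λ5-phosphanylidene)pentadeca-5,9,13-trienoate
Product: 16 ethyl (2E,5E,9E)-2-[(3R)-5-[(tert-butyldimethylsilyl)oxy]-3-(1,3-dioxolan-2-yloxy)-4-oxopentylidene]-6,10,14-trimethylpentadeca-5,9,13-trienoate
Conditions: CH2Cl2, 0 °C → rt
Reagents that add atoms: none
Why: The α-branched ester-stabilised ylide should react only with the aldehyde (not the ketone) and give the E-trisubstituted enoate (Wittig reaction under thermodynamic control), and it is too weak a base to epimerise C5.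

Step 11
Reactants: 16 ethyl (2E,5E,9E)-2-[(3R)-5-[(tert-butyldimethylsilyl)oxy]-3-(1,3-dioxolan-2-yloxy)-4-oxopentylidene]-6,10,14-trimethylpentadeca-5,9,13-trienoate
Product: 20 ethyl (2E,5E,9E)-2-{2-[(7R)-8-{[(tert-butyldimethylsilyl)oxy]methyl}-1,4,6-trioxaspiro[4.4]non-8-en-7-yl]ethylidene}-6,10,14-trimethylpentadeca-5,9,13-trienoate, via lithium alkoxide adduct 17 (not isolated), via diazoalkene 18 (not isolated), via alkylidene carbene 19 (not isolated)
Conditions: Me3SiCHN2, n-BuLi, THF, −78 °C; then 16, −78 → 0 °C; NaHCO3 work-up, Et3N-buffered silica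
Reagents that add atoms: trimethylsilyldiazomethane, C[Si](C)(C)C=[N+]=[N-]
Why: Proposed new method: Lithiated trimethylsilyldiazomethane adds to the C4 ketone, adduct 17 collapses by silyl transfer and loss of silanolate to diazoalkene 18, and loss of N2 gives alkylidene carbene 19, whose divalent carbon is the future C3; its vacant p orbital takes the hydridic C–H of the O1-bound orthoformate carbon (the future C2) in a concerted 1,5-insertion that forms C2–C3 and moves that hydrogen onto C3. The closest known reaction type is the alkylidene-carbene 1,5-C–H insertion of α-alkoxy ketones into the ether C–H α to oxygen, which gives 2,5-dihydrofurans under these conditions; new here is that the C–H belongs to an orthoformate, so the ring carbon arrives at the carboxyl oxidation level. The 2,5-dihydrofuran ring O1–C2–C3=C4–C5 closes by this insertion through a five-membered cyclic array, a 5-ring closure by C–C bond formation at the carbene carbon. No stereocentre is created: spiro C2 carries two identical dioxolane oxygens, C5 is not touched, and the carbene has no E/Z geometry, so nothing has to be controlled at C3=C4. The selectivity needed is site selectivity among carbene pathways, and the substrate is built to secure it: the orthoformate C–H is tertiary and flanked by three oxygens, the CH2OSi arm has no C–H in the 1,5-position, neither C4 substituent migrates readily in a 1,2-shift, and the only alkene within reach (C5–CH2–CH=C) is an electron-poor enoate that resists the electrophilic carbene. Attack of the reagent on the ketone and not on the ester should follow from activation of the ketone by its two α-oxygen substituents at −78 °C.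

Step 12
Reactants: 20 ethyl (2E,5E,9E)-2-{2-[(7R)-8-{[(tert-butyldimethylsilyl)oxy]methyl}-1,4,6-trioxaspiro[4.4]non-8-en-7-yl]ethylidene}-6,10,14-trimethylpentadeca-5,9,13-trienoate
Product: 21 (2E,5E,9E)-2-{2-[(7R)-8-{[(tert-butyldimethylsilyl)oxy]methyl}-1,4,6-trioxaspiro[4.4]non-8-en-7-yl]ethylidene}-6,10,14-trimethylpentadeca-5,9,13-trien-1-ol
Conditions: LiAlH4, Et2O, −20 → 0 °C; Fieser work-up
Reagents that add atoms: none
Why: 1,2-Reduction of the α-alkyl enoate by LiAlH4 should give the allylic alcohol while the ortho ester (inert to hydride without a Lewis acid), the silyl ether and the isolated alkenes survive.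

Step 13
Reactants: 21 (2E,5E,9E)-2-{2-[(7R)-8-{[(tert-butyldimethylsilyl)oxy]methyl}-1,4,6-trioxaspiro[4.4]non-8-en-7-yl]ethylidene}-6,10,14-trimethylpentadeca-5,9,13-trien-1-ol
Product: 23 Hippolide E, via butenolide silyl ether 22 (not isolated)
Conditions: AcOH/THF/H2O (3:1:1), rt
Reagents that add atoms: water, O
Why: Mild aqueous acid should hydrolyse the spiro ortho ester to the lactone (any ring-opened 2-hydroxyethyl Z-hydroxy-enoate relactonises) and then cleave the primary silyl ether, without affecting C5 or the trisubstituted alkenes.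

**Compound list**
1 | (2E,6E)-farnesol | CC(C)=CCC/C(C)=C/CC/C(C)=C/CO | starting material
2 | (2E,6E)-farnesal | CC(C)=CCC/C(C)=C/CC/C(C)=C/C=O | intermediate
3 | (3E,7E)-4,8,12-trimethyltrideca-1,3,7,11-tetraene | CC(C)=CCC/C(C)=C/CC/C(C)=C/C=C | intermediate
4 | 9-[(3E,7E)-4,8,12-trimethyltrideca-3,7,11-trien-1-yl]-9-borabicyclo[3.3.1]nonane | CC(C)=CCC/C(C)=C/CC/C(C)=C/CCB1C2CCCC1CCC2 | intermediate
5 | ethyl (5E,9E)-2-bromo-6,10,14-trimethylpentadeca-5,9,13-trienoate (racemic) | CC(C)=CCC/C(C)=C/CC/C(C)=C/CCC(Br)C(=O)OCC | intermediate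
6 | [(5E,9E)-1-ethoxy-6,10,14-trimethyl-1-oxopentadeca-5,9,13-trien-2-yl]triphenylphosphonium bromide | CC(C)=CCC/C(C)=C/CC/C(C)=C/CCC(C(=O)OCC)[P+](c1ccccc1)(c1ccccc1)c1ccccc1.[Br-] | intermediate
7 | ethyl (5E,9E)-6,10,14-trimethyl-2-(triphenyl-λ5-phosphanylidene)pentadeca-5,9,13-trienoate | CC(C)=CCC/C(C)=C/CC/C(C)=C/CCC(C(=O)OCC)=P(c1ccccc1)(c1ccccc1)c1ccccc1 | intermediate
8 | 2-methylidenepropane-1,3-diol | C=C(CO)CO | starting material
9 | 2-{[(tert-butyldimethylsilyl)oxy]methyl}prop-2-en-1-ol | C=C(CO)CO[Si](C)(C)C(C)(C)C | intermediate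
10 | 2-{[(tert-butyldimethylsilyl)oxy]methyl}prop-2-enal | C=C(C=O)CO[Si](C)(C)C(C)(C)C | intermediate
11 | (3R)-2-{[(tert-butyldimethylsilyl)oxy]methyl}hexa-1,5-dien-3-yl diisopinocampheylborinate | C=CC[C@@H](OB([C@H]1C[C@H]2C[C@H](C2(C)C)[C@@H]1C)[C@H]1C[C@H]2C[C@H](C2(C)C)[C@@H]1C)C(=C)CO[Si](C)(C)C(C)(C)C | intermediate
12 | (3R)-2-{[(tert-butyldimethylsilyl)oxy]methyl}hexa-1,5-dien-3-ol | C=CC[C@@H](O)C(=C)CO[Si](C)(C)C(C)(C)C | intermediate
13 | 2-{[(3R)-2-{[(tert-butyldimethylsilyl)oxy]methyl}hexa-1,5-dien-3-yl]oxy}-1,3-dioxolane | C=CC[C@@H](OC1OCCO1)C(=C)CO[Si](C)(C)C(C)(C)C | intermediate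
14 | bis-ozonide (bis-1,2,4-trioxolane) of 13, mixture of isomers at the new ring carbons | C1OOC(O1)C[C@@H](OC2OCCO2)C3(CO[Si](C)(C)C(C)(C)C)OCOO3 | intermediate
15 | (3R)-5-[(tert-butyldimethylsilyl)oxy]-3-(1,3-dioxolan-2-yloxy)-4-oxopentanal | O=CC[C@@H](OC1OCCO1)C(=O)CO[Si](C)(C)C(C)(C)C | intermediate
16 | ethyl (2E,5E,9E)-2-[(3R)-5-[(tert-butyldimethylsilyl)oxy]-3-(1,3-dioxolan-2-yloxy)-4-oxopentylidene]-6,10,14-trimethylpentadeca-5,9,13-trienoate | CC(C)=CCC/C(C)=C/CC/C(C)=C/CC/C(=C\C[C@@H](OC1OCCO1)C(=O)CO[Si](C)(C)C(C)(C)C)C(=O)OCC | intermediate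
17 | lithium alkoxide of the tertiary diazo(trimethylsilyl)methyl carbinol from 16 (both epimers at the carbinol carbon) | CC(C)=CCC/C(C)=C/CC/C(C)=C/CC/C(=C\C[C@@H](OC1OCCO1)C([O-])(CO[Si](C)(C)C(C)(C)C)C(=[N+]=[N-])[Si](C)(C)C)C(=O)OCC.[Li+] | intermediate
18 | diazoalkene from 17 | CC(C)=CCC/C(C)=C/CC/C(C)=C/CC/C(=C\C[C@@H](OC1OCCO1)C(=C=[N+]=[N-])CO[Si](C)(C)C(C)(C)C)C(=O)OCC | intermediate
19 | alkylidene carbene from 18 | CC(C)=CCC/C(C)=C/CC/C(C)=C/CC/C(=C\C[C@@H](OC1OCCO1)C(=[C])CO[Si](C)(C)C(C)(C)C)C(=O)OCC | intermediate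
20 | ethyl (2E,5E,9E)-2-{2-[(7R)-8-{[(tert-butyldimethylsilyl)oxy]methyl}-1,4,6-trioxaspiro[4.4]non-8-en-7-yl]ethylidene}-6,10,14-trimethylpentadeca-5,9,13-trienoate | CC(C)=CCC/C(C)=C/CC/C(C)=C/CC/C(=C\C[C@H]1OC2(OCCO2)C=C1CO[Si](C)(C)C(C)(C)C)C(=O)OCC | intermediate
21 | (2E,5E,9E)-2-{2-[(7R)-8-{[(tert-butyldimethylsilyl)oxy]methyl}-1,4,6-trioxaspiro[4.4]non-8-en-7-yl]ethylidene}-6,10,14-trimethylpentadeca-5,9,13-trien-1-ol | CC(C)=CCC/C(C)=C/CC/C(C)=C/CC/C(=C\C[C@H]1OC2(OCCO2)C=C1CO[Si](C)(C)C(C)(C)C)CO | intermediate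
22 | 4-O-silyl Hippolide E: (5R)-4-{[(tert-butyldimethylsilyl)oxy]methyl}-5-[(2E,6E,10E)-3-(hydroxymethyl)-7,11,15-trimethylhexadeca-2,6,10,14-tetraen-1-yl]furan-2(5H)-one | CC(C)=CCC/C(C)=C/CC/C(C)=C/CC/C(=C\C[C@H]1OC(=O)C=C1CO[Si](C)(C)C(C)(C)C)CO | intermediate
23 | Hippolide E: (5R)-4-(hydroxymethyl)-5-[(2E,6E,10E)-3-(hydroxymethyl)-7,11,15-trimethylhexadeca-2,6,10,14-tetraen-1-yl]furan-2(5H)-one | CC(C)=CCC/C(C)=C/CC/C(C)=C/CC/C(=C\C[C@H]1OC(=O)C=C1CO)CO | target

**Step count and risks**
Total steps: 13. Longest linear sequence: 9 (steps 5–13, from 8); the chain branch (steps 1–4) joins at step 10.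

Risk 1, step 11 (Proposed new method). The carbene may be diverted before it reaches the orthoformate C–H: capture by a dioxolane oxygen (oxonium ylide), addition to the neighbouring enoate alkene, or silyl migration at the alkoxide stage. C5 could also epimerise by enolisation of the ketone before the reagent adds. The fallback uses only known chemistry and moves C2 to the acetal oxidation level; it sets out from 12 and returns at 23. Dienol 12 would be converted with MOMCl/iPr2NEt into the methoxymethyl ether F1, ozonolysed as in step 9 to keto-aldehyde F2, and joined with 7 as in step 10 to ketone F3. Lithiated trimethylsilyldiazomethane should then give, by the established alkylidene-carbene 1,5-insertion into the ether C–H α to oxygen, the 2-methoxy-2,5-dihydrofuran F4 (both acetal epimers, which converge later). LiAlH4 would give allylic alcohol F5 and TBSCl/imidazole the bis-silyl ether F6. Brief buffered hydrolysis (PPTS, wet acetone, 0 °C, stopped before dehydration to the furan) would give lactol F7, MnO2 would oxidise it to the bis-silyl butenolide F8, and HF·pyridine would give 23.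

Risk 2, step 9. Excess ozone may oxidise the orthoformate C–H, and the free keto-aldehyde may lose the O1 substituent by β-elimination or epimerise at C5 before it is olefinated. The fallback avoids the free keto-aldehyde by forming the ketone after the olefination; it sets out from 13 and returns at 16. Ozonolysis of 13 in CH2Cl2/MeOH with NaBH4 work-up would give the diol F9 (both epimers at the new secondary carbinol, which is oxidised later). Copper/TEMPO aerobic oxidation of the primary alcohol in the presence of ylide 7 (tandem oxidation–Wittig, the aldehyde being trapped as it forms) would give the hydroxy enoate F10. Parikh–Doering oxidation of the secondary alcohol would give 16.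

Risk 3, step 8. The acid-catalysed exchange may stall at equilibrium on the hindered allylic alcohol, or the mixed orthoformate may revert to the formate on purification. The fallback replaces the equilibrium exchange by an irreversible O-alkylation under basic conditions; it sets out from 12 and returns at 13. The potassium alkoxide of 12 (KHMDS, THF, −78 °C) would be treated with 1,3-dioxolan-2-ylium tetrafluoroborate (prepared from 2-methoxy-1,3-dioxolane and BF3·OEt2), which gives 13 directly and makes no new compound.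

**Further compounds**
F1 | step 11 | tert-butyl{[(3R)-3-(methoxymethoxy)-2-methylidenehex-5-en-1-yl]oxy}dimethylsilane | C=CC[C@@H](OCOC)C(=C)CO[Si](C)(C)C(C)(C)C
F2 | step 11 | (3R)-5-[(tert-butyldimethylsilyl)oxy]-3-(methoxymethoxy)-4-oxopentanal | O=CC[C@@H](OCOC)C(=O)CO[Si](C)(C)C(C)(C)C
F3 | step 11 | ethyl (2E,5E,9E)-2-[(3R)-5-[(tert-butyldimethylsilyl)oxy]-3-(methoxymethoxy)-4-oxopentylidene]-6,10,14-trimethylpentadeca-5,9,13-trienoate | CC(C)=CCC/C(C)=C/CC/C(C)=C/CC/C(=C\C[C@@H](OCOC)C(=O)CO[Si](C)(C)C(C)(C)C)C(=O)OCC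
F4 | step 11 | ethyl (2E,5E,9E)-2-{2-[(2R)-3-{[(tert-butyldimethylsilyl)oxy]methyl}-5-methoxy-2,5-dihydrofuran-2-yl]ethylidene}-6,10,14-trimethylpentadeca-5,9,13-trienoate (acetal epimers) | CC(C)=CCC/C(C)=C/CC/C(C)=C/CC/C(=C\C[C@H]1OC(OC)C=C1CO[Si](C)(C)C(C)(C)C)C(=O)OCC
F5 | step 11 | (2E,5E,9E)-2-{2-[(2R)-3-{[(tert-butyldimethylsilyl)oxy]methyl}-5-methoxy-2,5-dihydrofuran-2-yl]ethylidene}-6,10,14-trimethylpentadeca-5,9,13-trien-1-ol | CC(C)=CCC/C(C)=C/CC/C(C)=C/CC/C(=C\C[C@H]1OC(OC)C=C1CO[Si](C)(C)C(C)(C)C)CO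
F6 | step 11 | tert-butyldimethylsilyl ether of F5 | CC(C)=CCC/C(C)=C/CC/C(C)=C/CC/C(=C\C[C@H]1OC(OC)C=C1CO[Si](C)(C)C(C)(C)C)CO[Si](C)(C)C(C)(C)C
F7 | step 11 | lactol (2,5-dihydrofuran-2-ol) from F6 | CC(C)=CCC/C(C)=C/CC/C(C)=C/CC/C(=C\C[C@H]1OC(O)C=C1CO[Si](C)(C)C(C)(C)C)CO[Si](C)(C)C(C)(C)C
F8 | step 11 | bis(tert-butyldimethylsilyl) ether of Hippolide E | CC(C)=CCC/C(C)=C/CC/C(C)=C/CC/C(=C\C[C@H]1OC(=O)C=C1CO[Si](C)(C)C(C)(C)C)CO[Si](C)(C)C(C)(C)C
F9 | step 9 | (3R)-5-[(tert-butyldimethylsilyl)oxy]-3-(1,3-dioxolan-2-yloxy)pentane-1,4-diol (C4 epimers) | OCC[C@@H](OC1OCCO1)C(O)CO[Si](C)(C)C(C)(C)C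
F10 | step 9 | ethyl (2E,5E,9E)-2-[(3R)-5-[(tert-butyldimethylsilyl)oxy]-3-(1,3-dioxolan-2-yloxy)-4-hydroxypentylidene]-6,10,14-trimethylpentadeca-5,9,13-trienoate (carbinol epimers) | CC(C)=CCC/C(C)=C/CC/C(C)=C/CC/C(=C\C[C@@H](OC1OCCO1)C(O)CO[Si](C)(C)C(C)(C)C)C(=O)OCC
F0 | step 8 | none | none
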